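The cyclohexane of the target carries a vinyl group on quaternary C10 and a hydroxyisopropenyl group on the adjacent C5, cis to each other. Together they form a 1,5-diene (C2=C1–C10–C5–C4=C3), the retron of a Cope rearrangement. Breaking C5–C10 and joining C2–C3 leads back to a ten-membered germacra-1(10),4,11(13)-trien-6α,12-olide with a ring-trans C1=C10 and a ring-cis C4=C5 alkene. Heating this macrocycle contracts it to the cyclohexane and sets C5 and C10 in one operation. The precursor is assembled from a glycidol-derived alkenyl iodide and a butynediol-derived diene by B-alkyl Suzuki coupling, closed with CrCl2 and acylated at O8.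

Key step: step 17

Remark on numbering: germacrane atom numbers (C1–C15) are kept for all intermediates and for the rearranged products; α/β use the usual orientation with H7 α.

Remark on the structures: target, Cope precursor 26 and Cope product 27 agree with each other, so no skeletal correction was needed. C6, C7 and C8 are identical in 26 and 27. In 26, C9 is trans to C2 across C1=C10, and C3 is cis to C6 across C4=C5 (formally E by the sequence rules because of the C15 oxygen).

Remark on the precursor design: C15 carries a tert-butyldiphenylsilyl ether so that the C8 triethylsilyl ether can be removed selectively before acylation. C8 is taken from (R)-glycidol, and the two butynediol hydroxyls are differentiated by monosilylation before hydroalumination.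

Assumption: (R)-glycidol, LiC≡CH·H2NCH2CH2NH2 and CH2=CHBF3K are purchased.

Step 1
Reactants: 1 but-2-yne-1,4-diol
Product: 2 4-[(tert-butyldiphenylsilyl)oxy]but-2-yn-1-ol
Conditions: TBDPSCl (1 equiv), imidazole, DMF, 0 °C to rt, diol in threefold excess
Reagents that add atoms: tert-butyl(chloro)diphenylsilane, CC(C)(C)[Si](Cl)(c1ccccc1)c1ccccc1
Why: Silyl ether formation on a cheap symmetric diol used in excess should give mainly the monoether, the remaining diol being washed out with water.

Step 2
Reactants: 2 4-[(tert-butyldiphenylsilyl)oxy]but-2-yn-1-ol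
Product: 4 (Z)-4-[(tert-butyldiphenylsilyl)oxy]-3-iodobut-2-en-1-ol, via cyclic sodium alkenylalanate 3 (not isolated)
Conditions: NaAlH2(OCH2CH2OCH3)2, THF, 0 °C; then I2, THF, −78 °C
Reagents that add atoms: iodine, II
Why: Hydroxyl-directed trans-hydroalumination of the propargylic alcohol puts hydride on C5 and aluminium on C4 inside a five-membered alanate, and iodinolysis with retention should give the alkenyl iodide with iodine cis to C6, which fixes the later ring-cis C4=C5 geometry.

Step 3
Reactants: 4 (Z)-4-[(tert-butyldiphenylsilyl)oxy]-3-iodobut-2-en-1-ol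
Product: 5 (E)-3-{[(tert-butyldiphenylsilyl)oxy]methyl}penta-2,4-dien-1-ol
Conditions: CH2=CHBF3K, PdCl2(dppf) (cat.), Cs2CO3, THF/H2O, 70 °C
Reagents that add atoms: potassium vinyltrifluoroborate, [K+].C=C[B-](F)(F)F
Why: Suzuki–Miyaura vinylation of an alkenyl iodide proceeds with retention of alkene geometry and tolerates the free allylic alcohol and the silyl ether.

Step 4
Reactants: 6 (R)-glycidol
Product: 7 (S)-pent-4-yne-1,2-diol
Conditions: LiC≡CH·H2NCH2CH2NH2 (3 equiv), DMSO, 0 °C to rt
Reagents that add atoms: lithium acetylide–ethylenediamine complex, [Li+].[C-]#C.NCCN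
Why: SN2 opening of the terminal epoxide at its CH2 carbon by acetylide leaves the stereocentre untouched, so C8 comes from the chiral pool, and the competing epoxide migration of the glycidol alkoxide only regenerates the same enantiomer.

Step 5
Reactants: 7 (S)-pent-4-yne-1,2-diol
Product: 8 (S)-4,5-bis[(triethylsilyl)oxy]pent-1-yne
Conditions: TESCl, imidazole, DMF, 0 °C to rt
Reagents that add atoms: chlorotriethylsilane, CC[Si](Cl)(CC)CC
Why: Exhaustive silylation of both hydroxyls is routine and prepares the differentiation of the primary and the secondary oxygen in step 7.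

Step 6
Reactants: 8 (S)-4,5-bis[(triethylsilyl)oxy]pent-1-yne
Product: 10 (2S,4E)-5-iodo-4-methyl-1,2-bis[(triethylsilyl)oxy]pent-4-ene, via alkenyldimethylalane 9 (not isolated)
Conditions: AlMe3, Cp2ZrCl2 (cat.), CH2Cl2, 0 °C to rt; then I2, THF, −30 °C; NaHCO3 quench
Reagents that add atoms: trimethylaluminium, C[Al](C)C; iodine, II
Why: Zirconium-catalysed Negishi carboalumination adds methyl and aluminium syn across the terminal alkyne with methyl on the internal carbon, and iodinolysis with retention should give the (E)-iodide that becomes the ring-trans C1=C10 bond bearing C14.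

Step 7
Reactants: 10 (2S,4E)-5-iodo-4-methyl-1,2-bis[(triethylsilyl)oxy]pent-4-ene
Product: 12 (2S,4E)-5-iodo-4-methyl-2-[(triethylsilyl)oxy]pent-4-enal, via alkoxydimethylsulfonium chloride 11 (not isolated)
Conditions: (COCl)2, DMSO (excess), CH2Cl2, −78 to −40 °C; then Et3N, −78 to 0 °C
Reagents that add atoms: none
Why: Under Swern conditions with excess activated DMSO a primary triethylsilyl ether is cleaved and oxidised in the flask while the hindered secondary one survives, and the cold amine quench should leave the α-silyloxy stereocentre intact.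

Step 8
Reactants: 12 (2S,4E)-5-iodo-4-methyl-2-[(triethylsilyl)oxy]pent-4-enal; 13 methyl acrylate
Product: 14 methyl (4S,6E)-3-hydroxy-7-iodo-6-methyl-2-methylidene-4-[(triethylsilyl)oxy]hept-6-enoate (both C3 epimers)
Conditions: DABCO (1 equiv), methyl acrylate (excess), MeOH (cat.), rt
Reagents that add atoms: none
Why: Morita–Baylis–Hillman addition is favoured for α-oxygenated aldehydes, and the new carbinol centre (C7) needs no control because it becomes sp2 in step 11.

Step 9
Reactants: 5 (E)-3-{[(tert-butyldiphenylsilyl)oxy]methyl}penta-2,4-dien-1-ol; 14 Baylis–Hillman adduct (alkenyl iodide)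
Product: 16 methyl (4S,6E,10E)-10-{[(tert-butyldiphenylsilyl)oxy]methyl}-3,12-dihydroxy-6-methyl-2-methylidene-4-[(triethylsilyl)oxy]dodeca-6,10-dienoate, via B-alkyl-9-BBN borane 15 (not isolated)
Conditions: 9-BBN-H (2.2 equiv), THF, 0 °C to rt; then 14, PdCl2(dppf) (cat.), AsPh3, Cs2CO3, DMF/H2O, rt
Reagents that add atoms: none
Why: 9-BBN should add only to the terminal alkene of the diene with boron on the terminal carbon C2 (the hydroxyl being borylated in passing), and B-alkyl Suzuki–Miyaura coupling with the (E)-alkenyl iodide forms C1–C2 with retention of both trisubstituted alkenes under mild aqueous base.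

Step 10
Reactants: 16 triene diol
Product: 17 methyl (4S,6E,10E)-10-{[(tert-butyldiphenylsilyl)oxy]methyl}-3-hydroxy-6-methyl-2-methylidene-12-oxo-4-[(triethylsilyl)oxy]dodeca-6,10-dienoate
Conditions: TEMPO (cat.), PhI(OAc)2, CH2Cl2, rt
Reagents that add atoms: none
Why: Oxoammonium oxidation with TEMPO and PhI(OAc)2 is selective for the primary allylic alcohol over the secondary one and should give the enal without isomerising the C4=C5 bond.

Step 11
Reactants: 17 hydroxy enal
Product: 18 methyl (2Z,4S,6E,10E)-2-(bromomethyl)-10-{[(tert-butyldiphenylsilyl)oxy]methyl}-6-methyl-12-oxo-4-[(triethylsilyl)oxy]dodeca-2,6,10-trienoate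
Conditions: NBS, Me2S, CH2Cl2, 0 °C to rt
Reagents that add atoms: N-bromosuccinimide, O=C1CCC(=O)N1Br
Why: Corey–Kim-type activation of the Baylis–Hillman alcohol as an alkoxysulfonium salt followed by SN2′ attack of bromide at C13 should convert both C7 epimers into the same thermodynamically preferred (Z)-2-(bromomethyl)enoate without touching the aldehyde or the silyl ethers.

Step 12
Reactants: 18 bromo enal
Product: 20 15-[(tert-butyldiphenylsilyl)oxy]-8α-[(triethylsilyl)oxy]germacra-1(10),4,11(13)-trien-6α,12-olide (C1=C10 ring-trans; C4=C5 ring-cis; trans-fused lactone), via macrocyclic hydroxy ester 19 (not isolated)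
Conditions: CrCl2 (10 equiv), THF, rt, slow addition to 2 mM; then PPTS (cat.), toluene, 40 °C
Reagents that add atoms: none
Why: In this Nozaki–Hiyama-type allylation, divalent chromium turns the allylic bromide into an allylchromium species that adds through C7 to the aldehyde in a chair transition state with both tether ends equatorial (6,7-anti), while C8 keeps its hydrogen in the allyl plane and its silyloxy group anti to the incoming aldehyde (7,8-anti), after which the C6 hydroxyl lactonises onto the ester.

Step 13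
Reactants: 20 silylated lactone
Product: 21 15-[(tert-butyldiphenylsilyl)oxy]-8α-hydroxygermacra-1(10),4,11(13)-trien-6α,12-olide
Conditions: HF·pyridine, pyridine, THF, 0 °C
Reagents that add atoms: none
Why: Buffered fluoride desilylation cleaves the secondary triethylsilyl ether much faster than the primary tert-butyldiphenylsilyl ether, and the non-acidic medium avoids transannular cyclisation of the 1,5-diene.

Step 14
Reactants: 22 methyl (R)-3-hydroxy-2-methylpropanoate
Product: 23 methyl (R)-3-[(tert-butyldimethylsilyl)oxy]-2-methylpropanoate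
Conditions: TBSCl, imidazole, CH2Cl2, rt
Reagents that add atoms: tert-butyl(chloro)dimethylsilane, CC(C)(C)[Si](C)(C)Cl
Why: Standard silyl ether formation at the primary alcohol does not involve the α-stereocentre.

Step 15
Reactants: 23 methyl (R)-3-[(tert-butyldimethylsilyl)oxy]-2-methylpropanoate
Product: 24 (R)-3-[(tert-butyldimethylsilyl)oxy]-2-methylpropanoic acid
Conditions: LiOH, THF/MeOH/H2O, 0 °C to rt; then aq. HCl to pH 4
Reagents that add atoms: lithium hydroxide, [Li+].[OH-]
Why: Mild saponification of the methyl ester at low temperature should proceed without enolisation of the α-methyl stereocentre or loss of the silyl ether.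

Step 16
Reactants: 21 C8 alcohol; 24 (R)-3-[(tert-butyldimethylsilyl)oxy]-2-methylpropanoic acid
Product: 26 8α-{[(2R)-3-(tert-butyldimethylsilyloxy)-2-methylpropanoyl]oxy}-15-[(tert-butyldiphenylsilyl)oxy]germacra-1(10),4,11(13)-trien-6α,12-olide (C1=C10 ring-trans; C4=C5 ring-cis), via mixed anhydride 25 (not isolated)
Conditions: 2,4,6-Cl3C6H2COCl, Et3N, THF, rt; then 21, DMAP, toluene, rt
Reagents that add atoms: none
Why: Yamaguchi esterification acylates hindered secondary alcohols under conditions that should neither epimerise the α-methyl acid nor disturb the exocyclic methylene lactone.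

Step 17
Reactants: 26 bis-silylated germacratrienolide
Product: 27 8α-{[(2R)-3-(tert-butyldimethylsilyloxy)-2-methylpropanoyl]oxy}-15-[(tert-butyldiphenylsilyl)oxy]-10-epi-elema-1,3,11(13)-trien-6α,12-olide (H5α; vinyl β and methyl α on C10)
Conditions: toluene (5 mM), BHT (cat.), sealed tube, 190 °C; separation and reheating of recovered 26
Reagents that add atoms: none
Why: The step is a concerted [3,3]-sigmatropic shift in which C5–C10 forms as C2–C3 breaks through a chair array of C10, C1, C2, C3, C4 and C5, turning the two ring alkenes into the C1=C2 vinyl and C3=C4 isopropenyl groups. The closest known reaction type is the thermal Cope rearrangement of cyclodeca-1,5-dienes, as in germacranolide-to-elemanolide conversions and the rearrangement of (E,Z)-germacradienes to cis-divinylcyclohexanes. The cyclohexane C5–C6–C7–C8–C9–C10 is closed transannularly across the ten-membered ring, as a ring contraction that needs no new tether. C5 is controlled by the trans-fused lactone, which allows only the nascent chair with O6, C11 and O8 equatorial, so C4 ends up trans to O6 (H5 α); C10 is controlled by the alkene geometries, because the ring-trans C1=C10 places C9 equatorial and the ring-cis C4=C5 places C6 axial in the Cope chair, which leaves the vinyl group axial and cis to the C5 substituent. The step needs chair over boat selectivity and intact alkene geometries, which the rigid lactone and the defined alkenes of 26 should secure; the shift is reversible, so recovered 26 is recycled, and BHT suppresses radical loss of the methylene lactone.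

Step 18
Reactants: 27 bis-silylated elemanolide
Product: 28 CNP0133858.4
Conditions: HF·pyridine (excess), THF/pyridine, 0 °C to rt
Reagents that add atoms: none
Why: Fluoride-mediated desilylation should remove both the tert-butyldimethylsilyl and the tert-butyldiphenylsilyl ether under mildly acidic, non-nucleophilic conditions that leave the α-methylene lactone, the ester and the allylic alcohol untouched.

Compound list

1 | but-2-yne-1,4-diol | OCC#CCO | starting material
2 | 4-[(tert-butyldiphenylsilyl)oxy]but-2-yn-1-ol | OCC#CCO[Si](c1ccccc1)(c1ccccc1)C(C)(C)C | intermediate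
3 | sodium 3-{[(tert-butyldiphenylsilyl)oxy]methyl}-2,2-bis(2-methoxyethoxy)-2,5-dihydro-1,2-oxaluminol-2-uide (cyclic alkenylalanate) | [Na+].COCCO[Al-]1(OCCOC)OCC=C1CO[Si](c1ccccc1)(c1ccccc1)C(C)(C)C | intermediate (not isolated)
4 | (Z)-4-[(tert-butyldiphenylsilyl)oxy]-3-iodobut-2-en-1-ol (iodine cis to CH2OH) | OC/C=C(\I)CO[Si](c1ccccc1)(c1ccccc1)C(C)(C)C | intermediate
5 | (E)-3-{[(tert-butyldiphenylsilyl)oxy]methyl}penta-2,4-dien-1-ol (vinyl cis to CH2OH) | OC/C=C(\C=C)CO[Si](c1ccccc1)(c1ccccc1)C(C)(C)C | intermediate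
6 | (R)-glycidol, (2R)-oxiran-2-ylmethanol | OC[C@@H]1CO1 | starting material
7 | (S)-pent-4-yne-1,2-diol | C#CC[C@H](O)CO | intermediate
8 | (S)-4,5-bis[(triethylsilyl)oxy]pent-1-yne | C#CC[C@H](O[Si](CC)(CC)CC)CO[Si](CC)(CC)CC | intermediate
9 | dimethyl{(1E,4S)-2-methyl-4,5-bis[(triethylsilyl)oxy]pent-1-en-1-yl}alane | C[Al](C)/C=C(\C)C[C@H](O[Si](CC)(CC)CC)CO[Si](CC)(CC)CC | intermediate (not isolated)
10 | (2S,4E)-5-iodo-4-methyl-1,2-bis[(triethylsilyl)oxy]pent-4-ene | I/C=C(\C)C[C@H](O[Si](CC)(CC)CC)CO[Si](CC)(CC)CC | intermediate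
11 | {[(2S,4E)-5-iodo-4-methyl-2-(triethylsilyloxy)pent-4-en-1-yl]oxy}dimethylsulfonium chloride | C[S+](C)OC[C@@H](O[Si](CC)(CC)CC)C/C(C)=C/I.[Cl-] | intermediate (not isolated)
12 | (2S,4E)-5-iodo-4-methyl-2-[(triethylsilyl)oxy]pent-4-enal | I/C=C(\C)C[C@H](O[Si](CC)(CC)CC)C=O | intermediate
13 | methyl acrylate | C=CC(=O)OC | starting material
14 | methyl (4S,6E)-3-hydroxy-7-iodo-6-methyl-2-methylidene-4-[(triethylsilyl)oxy]hept-6-enoate, both C3 epimers | I/C=C(\C)C[C@H](O[Si](CC)(CC)CC)C(O)C(=C)C(=O)OC | intermediate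
15 | 9-[(E)-5-(9-borabicyclo[3.3.1]nonan-9-yloxy)-3-{[(tert-butyldiphenylsilyl)oxy]methyl}pent-3-en-1-yl]-9-borabicyclo[3.3.1]nonane | C1CCC2CCCC1B2CC/C(CO[Si](c1ccccc1)(c1ccccc1)C(C)(C)C)=C\COB1C2CCCC1CCC2 | intermediate (not isolated)
16 | methyl (4S,6E,10E)-10-{[(tert-butyldiphenylsilyl)oxy]methyl}-3,12-dihydroxy-6-methyl-2-methylidene-4-[(triethylsilyl)oxy]dodeca-6,10-dienoate, both C3 epimers (chain C9 and C12 cis on C10=C11) | C=C(C(=O)OC)C(O)[C@@H](O[Si](CC)(CC)CC)C/C(C)=C/CC/C(CO[Si](c1ccccc1)(c1ccccc1)C(C)(C)C)=C\CO | intermediate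
17 | methyl (4S,6E,10E)-10-{[(tert-butyldiphenylsilyl)oxy]methyl}-3-hydroxy-6-methyl-2-methylidene-12-oxo-4-[(triethylsilyl)oxy]dodeca-6,10-dienoate, both C3 epimers | C=C(C(=O)OC)C(O)[C@@H](O[Si](CC)(CC)CC)C/C(C)=C/CC/C(CO[Si](c1ccccc1)(c1ccccc1)C(C)(C)C)=C\C=O | intermediate
18 | methyl (2Z,4S,6E,10E)-2-(bromomethyl)-10-{[(tert-butyldiphenylsilyl)oxy]methyl}-6-methyl-12-oxo-4-[(triethylsilyl)oxy]dodeca-2,6,10-trienoate | BrC/C(C(=O)OC)=C\[C@@H](O[Si](CC)(CC)CC)C/C(C)=C/CC/C(CO[Si](c1ccccc1)(c1ccccc1)C(C)(C)C)=C\C=O | intermediate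
19 | methyl 15-[(tert-butyldiphenylsilyl)oxy]-6α-hydroxy-8α-[(triethylsilyl)oxy]germacra-1(10),4,11(13)-trien-12-oate (C1=C10 ring-trans, C4=C5 ring-cis, H6β, H7α, H8β) | C/C1=C\CC/C(CO[Si](c2ccccc2)(c2ccccc2)C(C)(C)C)=C\[C@@H](O)[C@H](C(=C)C(=O)OC)[C@@H](O[Si](CC)(CC)CC)C1 | intermediate (not isolated)
20 | 15-[(tert-butyldiphenylsilyl)oxy]-8α-[(triethylsilyl)oxy]germacra-1(10),4,11(13)-trien-6α,12-olide (C1=C10 ring-trans, C4=C5 ring-cis, trans-fused lactone) | C/C1=C\CC/C(CO[Si](c3ccccc3)(c3ccccc3)C(C)(C)C)=C\[C@H]2OC(=O)C(=C)[C@@H]2[C@@H](O[Si](CC)(CC)CC)C1 | intermediate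
21 | 15-[(tert-butyldiphenylsilyl)oxy]-8α-hydroxygermacra-1(10),4,11(13)-trien-6α,12-olide (same alkene geometries and ring fusion) | C/C1=C\CC/C(CO[Si](c3ccccc3)(c3ccccc3)C(C)(C)C)=C\[C@H]2OC(=O)C(=C)[C@@H]2[C@@H](O)C1 | intermediate
22 | methyl (R)-3-hydroxy-2-methylpropanoate | COC(=O)[C@H](C)CO | starting material
23 | methyl (R)-3-[(tert-butyldimethylsilyl)oxy]-2-methylpropanoate | COC(=O)[C@H](C)CO[Si](C)(C)C(C)(C)C | intermediate
24 | (R)-3-[(tert-butyldimethylsilyl)oxy]-2-methylpropanoic acid | OC(=O)[C@H](C)CO[Si](C)(C)C(C)(C)C | intermediate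
25 | (R)-3-[(tert-butyldimethylsilyl)oxy]-2-methylpropanoic 2,4,6-trichlorobenzoic anhydride | O=C(OC(=O)[C@H](C)CO[Si](C)(C)C(C)(C)C)c1c(Cl)cc(Cl)cc1Cl | intermediate (not isolated)
26 | 8α-{[(2R)-3-(tert-butyldimethylsilyloxy)-2-methylpropanoyl]oxy}-15-[(tert-butyldiphenylsilyl)oxy]germacra-1(10),4,11(13)-trien-6α,12-olide (C1=C10 ring-trans, C4=C5 ring-cis, H6β, H7α, H8β) | C/C1=C\CC/C(CO[Si](c3ccccc3)(c3ccccc3)C(C)(C)C)=C\[C@H]2OC(=O)C(=C)[C@@H]2[C@@H](OC(=O)[C@H](C)CO[Si](C)(C)C(C)(C)C)C1 | intermediate
27 | 8α-{[(2R)-3-(tert-butyldimethylsilyloxy)-2-methylpropanoyl]oxy}-15-[(tert-butyldiphenylsilyl)oxy]-10-epi-elema-1,3,11(13)-trien-6α,12-olide (H5α, H6β, H7α, H8β; C10 vinyl β and methyl α, vinyl cis to the C5 substituent) | C=C[C@@]1(C)C[C@H](OC(=O)[C@H](C)CO[Si](C)(C)C(C)(C)C)[C@H]2C(=C)C(=O)O[C@@H]2[C@H]1C(=C)CO[Si](c1ccccc1)(c1ccccc1)C(C)(C)C | intermediate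
28 | CNP0133858.4, 15-hydroxy-8α-{[(2R)-3-hydroxy-2-methylpropanoyl]oxy}-10-epi-elema-1,3,11(13)-trien-6α,12-olide | C=C[C@@]1(C)C[C@H](OC(=O)[C@H](C)CO)[C@H]2C(=C)C(=O)O[C@@H]2[C@H]1C(=C)CO | target

Total step count: 18.
Longest linear sequence: 13 steps (steps 4–13 and 16–18, from (R)-glycidol 6).

Steps most likely to fail

Step 17. The equilibrium may be reached only slowly, at a temperature where the exocyclic methylene lactone is lost to radical oligomerisation, so repeated recycling would erode material. The fallback masks the Michael acceptor during heating. It sets out from 26: conjugate addition of thiophenol (PhSH, Et3N cat., THF, rt) should give the 13-phenylthio-11,13-dihydro lactone F1. Heating as in step 17 should then give the rearranged sulfide F2. NaIO4 in aqueous methanol oxidises sulfur only, to the sulfoxide F3. Thermal syn-elimination (toluene, 110 °C, CaCO3) restores the methylene group and returns to the route at 27.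

Step 12. The allylchromium intermediate may add through the chair in which the C8-bearing carbon is axial, the arrangement usual in open-chain additions of 2-(alkoxycarbonyl)allyl metals. That would give the C6 epimer and the cis-fused lactone series; oligomerisation is a second loss channel. The fallback corrects C6 after ring closure. It sets out from 18: the C6-epimeric hydroxy ester F4 (or its cis-lactone) is saponified with LiOH in aqueous THF to the hydroxy acid F5. Mitsunobu lactonisation (PPh3, diisopropyl azodicarboxylate, THF, 0 °C, dilute) then closes the γ-lactone with inversion at C6 and rejoins the route at 20.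

Step 8. The amine-catalysed addition to the hindered aldehyde may be slow, and enolisation at the α-silyloxy carbon would erode C8, the only stereocentre that controls all later ones. The fallback is a base-free vinylalumination. It sets out from 12: methyl propiolate is hydroaluminated with (i-Bu)2AlH and N-methylmorpholine N-oxide in THF at 0 °C to methyl 2-(diisobutylalumanyl)acrylate F6. This adds to the aldehyde at 0 °C and returns to the route at 14.

Further compounds
F1 | step 17 | 13-(phenylsulfanyl)-11,13-dihydro derivative of 26 (C11 configuration open) | C/C1=C\CC/C(CO[Si](c3ccccc3)(c3ccccc3)C(C)(C)C)=C\[C@H]2OC(=O)C(CSc3ccccc3)[C@@H]2[C@@H](OC(=O)[C@H](C)CO[Si](C)(C)C(C)(C)C)C1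
F2 | step 17 | 13-(phenylsulfanyl)-11,13-dihydro derivative of 27 (C11 configuration open) | C=C[C@@]1(C)C[C@H](OC(=O)[C@H](C)CO[Si](C)(C)C(C)(C)C)[C@H]2C(CSc3ccccc3)C(=O)O[C@@H]2[C@H]1C(=C)CO[Si](c1ccccc1)(c1ccccc1)C(C)(C)C
F3 | step 17 | 13-(phenylsulfinyl)-11,13-dihydro derivative of 27 | C=C[C@@]1(C)C[C@H](OC(=O)[C@H](C)CO[Si](C)(C)C(C)(C)C)[C@H]2C(CS(=O)c3ccccc3)C(=O)O[C@@H]2[C@H]1C(=C)CO[Si](c1ccccc1)(c1ccccc1)C(C)(C)C
F4 | step 12 | methyl 15-[(tert-butyldiphenylsilyl)oxy]-6β-hydroxy-8α-[(triethylsilyl)oxy]germacra-1(10),4,11(13)-trien-12-oate (C6 epimer of 19) | C/C1=C\CC/C(CO[Si](c2ccccc2)(c2ccccc2)C(C)(C)C)=C\[C@H](O)[C@H](C(=C)C(=O)OC)[C@@H](O[Si](CC)(CC)CC)C1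
F5 | step 12 | 15-[(tert-butyldiphenylsilyl)oxy]-6β-hydroxy-8α-[(triethylsilyl)oxy]germacra-1(10),4,11(13)-trien-12-oic acid | C/C1=C\CC/C(CO[Si](c2ccccc2)(c2ccccc2)C(C)(C)C)=C\[C@H](O)[C@H](C(=C)C(=O)O)[C@@H](O[Si](CC)(CC)CC)C1
F6 | step 8 | methyl 2-(diisobutylalumanyl)prop-2-enoate | C=C(C(=O)OC)[Al](CC(C)C)CC(C)C
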